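**Retrosynthetic overview**
1. Target ⇐ 6α,9α-diol butenolide (final acetylation of the only acylable OH); butenolide ⇐ (Z)-3-iodoallylic alcohol by Pd-catalysed carbonylative lactonisation ⇐ propargylic alcohol ⇐ terminal alkyne.
2. C11–C12 bond and 9α-OH ⇐ SN2 opening of a 9α,11-spiro-epoxide by a silylpropargyl anion; epoxide ⇐ 9(11)-exo-methylene ⇐ 8α-methyl-9-ketone (C8 set by thermodynamic enolate methylation).
3. 5α-H/6α-O trans-decalin ⇐ α-face hydroboration of a 4,4-dimethyl-Δ5-octalin ⇐ deconjugative gem-dimethylation and Wolff–Kishner reduction of the Wieland–Miescher enone.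
4. Ring order: ring B is the commercial cyclohexanedione; ring A is annulated onto it (Michael addition, then L-proline aldol sets C10); a ketoreductase then fixes the C9 carbinol and upgrades the ee; the butenolide ring is closed last.

**Assumptions and conventions**
- The SMILES is read literally as (5S,6S,8R,9R,10S): trans-decalin, 10β-Me, 5α-H, 6α-OAc (equatorial), 8α-Me (equatorial), 9α-OH (axial), 9β side chain.
- Positions are given in labdane numbering (decalin C1–C10, side chain and lactone C11–C16, 8-Me = C17, 4-Me2 = C18/C19, 10-Me = C20); α is the face opposite the 10-methyl.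
- The α-face selectivity of the epoxidation (step 13) is argued from conformational analysis, not from a known result on this substrate.

**Route**

Step 1
Reactants: 1 2-methylcyclohexane-1,3-dione; 2 methyl vinyl ketone
Product: 3 2-methyl-2-(3-oxobutyl)cyclohexane-1,3-dione
Conditions: H2O, AcOH (cat.), hydroquinone (cat.), 75 °C
Reagents that add atoms: none
Why: Michael addition of the acidic 1,3-dione to the enone gives the achiral (prochiral) triketone; no stereocentre is formed.

Step 2
Reactants: 3 2-methyl-2-(3-oxobutyl)cyclohexane-1,3-dione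
Product: 5 (S)-Wieland–Miescher ketone, via cis-ketol 4 (not isolated)
Conditions: L-proline (5 mol%), DMSO, rt
Reagents that add atoms: none
Why: Hajos–Parrish–Eder–Sauer–Wiechert reaction: the enamine aldol cyclisation differentiates the two enantiotopic ring carbonyls and sets the quaternary C10 as S (typically about 70% ee before upgrade), and ketol 4 dehydrates in situ.

Step 3
Reactants: 5 (S)-Wieland–Miescher ketone
Product: 6 (4aS,5S)-hydroxy enone
Conditions: ketoreductase (NADPH-dependent), NADP+ (cat.), i-PrOH, KH2PO4/K2HPO4 buffer pH 7, 30 °C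
Reagents that add atoms: none
Why: Biocatalytic ketone reduction: the ketoreductase reduces only the saturated C9 carbonyl of the (S)-enantiomer, delivering hydride to the α face (9β-OH, S), so residual (R)-5 stays unreduced and is removed, which gives 6 essentially enantiopure.

Step 4
Reactants: 6 (4aS,5S)-hydroxy enone
Product: 7 9β-benzyl ether of the enone
Conditions: benzyl 2,2,2-trichloroacetimidate, TfOH (cat.), CH2Cl2/cyclohexane, 0 °C → rt
Reagents that add atoms: benzyl 2,2,2-trichloroacetimidate, ClC(Cl)(Cl)C(=N)OCc1ccccc1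
Why: Acid-catalysed O-benzylation with the trichloroacetimidate protects the neopentyl 9β-OH without exposing the enone to base; no stereocentre changes.

Step 5
Reactants: 7 9β-benzyl ether of the enone
Product: 9 4,4-dimethyl-Δ5-3-ketone, via monomethyl enone 8 (not isolated)
Conditions: KOtBu (3 equiv), MeI (excess), THF, 0 °C → rt
Reagents that add atoms: iodomethane, IC
Why: Deconjugative α,α-dialkylation: the potassium dienolate is methylated twice at C4, which moves the double bond to Δ5 and installs the gem-dimethyl group while C9 and C10 are untouched.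

Step 6
Reactants: 9 4,4-dimethyl-Δ5-3-ketone
Product: 11 Δ5-octalin benzyl ether, via hydrazone 10 (not isolated)
Conditions: N2H4·H2O, KOH, diethylene glycol, 130 → 200 °C
Reagents that add atoms: none
Why: Wolff–Kishner reduction (Huang–Minlon procedure) converts the hindered C3 carbonyl into CH2 through hydrazone 10, and the benzyl ether and the isolated trisubstituted alkene are stable to hot base.

Step 7
Reactants: 11 Δ5-octalin benzyl ether
Product: 13 6α-alcohol, via alkylborane 12 (not isolated)
Conditions: BH3·THF, THF, 0 °C → rt; then NaOH, H2O2, H2O, 0 → 50 °C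
Reagents that add atoms: hydrogen peroxide, OO
Why: Hydroboration–oxidation: borane adds syn and anti-Markovnikov from the α face, opposite the axial 10β- and 4β-methyls, so H goes to C5 (5α-H, trans-decalin, S) and boron to C6, and oxidation with retention gives the equatorial 6α-OH (S).

Step 8
Reactants: 13 6α-alcohol
Product: 14 6α-TBS ether 9β-benzyl ether
Conditions: TBSOTf, 2,6-lutidine, CH2Cl2, 0 °C → rt
Reagents that add atoms: tert-butyldimethylsilyl triflate, CC(C)(C)[Si](C)(C)OS(=O)(=O)C(F)(F)F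
Why: Silylation with the triflate and a hindered base protects the hindered equatorial 6-OH as a silyl ether orthogonal to the benzyl ether.

Step 9
Reactants: 14 6α-TBS ether 9β-benzyl ether
Product: 15 9β-alcohol
Conditions: H2 (1 atm), Pd(OH)2/C, EtOAc, rt
Reagents that add atoms: none
Why: Hydrogenolysis cleaves only the benzyl ether (no alkene remains and the silyl ether is inert in EtOAc), freeing the 9β-OH.

Step 10
Reactants: 15 9β-alcohol
Product: 16 9-ketone
Conditions: Dess–Martin periodinane, CH2Cl2, rt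
Reagents that add atoms: none
Why: Dess–Martin oxidation converts the neopentyl secondary alcohol into the C9 ketone under neutral conditions with no epimerisable centre at risk.

Step 11
Reactants: 16 9-ketone
Product: 18 8α-methyl-9-ketone, via lithium enolate 17 (not isolated)
Conditions: LiN(iPr)2, THF, −78 °C; MeI, −78 → 0 °C; then NaOMe (cat.), MeOH, rt
Reagents that add atoms: iodomethane, IC
Why: Enolate alkylation: only C8 can be enolised (C10 is quaternary), and the alkoxide equilibration leaves the new methyl equatorial (8α, R), because the 8β epimer would be 1,3-diaxial to the 10β-methyl.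

Step 12
Reactants: 18 8α-methyl-9-ketone
Product: 19 9(11)-exo-methylene compound
Conditions: Ph3PCH3Br, KOtBu, toluene, 100 °C
Reagents that add atoms: methyltriphenylphosphonium bromide, C[P+](c1ccccc1)(c1ccccc1)c1ccccc1.[Br-]
Why: Wittig methylenation with the ylide in hot toluene converts the hindered ketone into the exocyclic alkene, and C8 keeps its thermodynamic 8α configuration even if it enolises.

Step 13
Reactants: 19 9(11)-exo-methylene compound
Product: 20 9α,11-spiro-epoxide
Conditions: mCPBA, NaHCO3, CH2Cl2, 0 °C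
Reagents that add atoms: 3-chloroperoxybenzoic acid, OOC(=O)c1cccc(Cl)c1
Why: Prilezhaev epoxidation: the peracid is expected to attack the exocyclic alkene axially from the α face, anti to the adjacent axial 10β-methyl, giving the epoxide with oxygen α at C9 (R), which fixes the 9α-O/9β-C relationship of the target.

Step 14
Reactants: 20 9α,11-spiro-epoxide
Product: 21 9α-hydroxy TMS-alkyne
Conditions: Me3SiC≡CCH3, n-BuLi, TMEDA, THF, −78 → 0 °C; then 20, DMPU, −78 °C → rt; H2O
Reagents that add atoms: 1-(trimethylsilyl)propyne, CC#C[Si](C)(C)C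
Why: SN2 epoxide opening by the silyl-directed propargylic organolithium at the primary C11 (no Lewis acid, so no Meinwald rearrangement) forms the C11–C12 bond and releases the 9α-OH with C9 untouched.

Step 15
Reactants: 21 9α-hydroxy TMS-alkyne
Product: 22 terminal alkyne
Conditions: K2CO3, MeOH, rt
Reagents that add atoms: none
Why: Base-mediated protodesilylation of the alkynylsilane unmasks the terminal alkyne, and the TBS ether is stable to K2CO3/MeOH.

Step 16
Reactants: 22 terminal alkyne
Product: 24 propargylic alcohol, via dilithio alkoxide-acetylide 23 (not isolated)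
Conditions: n-BuLi (2.2 equiv), THF, −78 → 0 °C; (CH2O)n, 0 °C → rt; H2O
Reagents that add atoms: formaldehyde (from paraformaldehyde), C=O
Why: Acetylide addition to formaldehyde (hydroxymethylation) adds C15 with its oxygen; the tertiary alkoxide forms no stable adduct.

Step 17
Reactants: 24 propargylic alcohol
Product: 26 (Z)-vinyl iodide, via cyclic vinylalanate 25 (not isolated)
Conditions: NaAlH2(OCH2CH2OMe)2, THF, 0 °C → rt; then I2, −78 → 0 °C
Reagents that add atoms: iodine, [I][I]
Why: Hydroxyl-directed trans-hydroalumination of the propargylic alcohol places aluminium on C13 in the five-membered alanate, and iodinolysis with retention gives the (Z)-3-iodoallylic alcohol with iodine cis to CH2OH.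

Step 18
Reactants: 26 (Z)-vinyl iodide
Product: 27 butenolide 6α-TBS ether
Conditions: CO (1 atm), PdCl2(PPh3)2 (5 mol%), K2CO3, THF, 50 °C
Reagents that add atoms: carbon monoxide, [C-]#[O+]
Why: Palladium-catalysed carbonylative lactonisation: zerovalent palladium formed in situ inserts into the carbon–iodine bond, CO insertion gives an acylpalladium species, and the cis CH2OH closes the five-membered ring with the carbonyl (C16) on C13, i.e. the α-substituted butenolide.

Step 19
Reactants: 27 butenolide 6α-TBS ether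
Product: 28 6α,9α-diol butenolide
Conditions: HF·pyridine, pyridine, THF, 0 °C → rt
Reagents that add atoms: none
Why: Fluoride-mediated desilylation under buffered, non-basic conditions frees the 6α-OH without conjugate addition or isomerisation at the butenolide.

Step 20
Reactants: 28 6α,9α-diol butenolide
Product: 29 target (CNP0205088.2)
Conditions: Ac2O, 4-(dimethylamino)pyridine (cat.), pyridine, CH2Cl2, rt
Reagents that add atoms: acetic anhydride, CC(=O)OC(C)=O
Why: DMAP-catalysed acylation esterifies the secondary equatorial 6α-OH, whereas the axial tertiary 9α-OH does not react at room temperature.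

**Compound list**
1 | 2-methylcyclohexane-1,3-dione | CC1C(=O)CCCC1=O | starting material
2 | methyl vinyl ketone (but-3-en-2-one) | CC(=O)C=C | starting material
3 | 2-methyl-2-(3-oxobutyl)cyclohexane-1,3-dione | CC(=O)CCC1(C)C(=O)CCCC1=O | intermediate
4 | cis-ketol, (4aS,8aS)-4a-hydroxy-8a-methylhexahydronaphthalene-1,6(2H,5H)-dione | O=C1CCC[C@]2(O)CC(=O)CC[C@]12C | intermediate (not isolated)
5 | (S)-Wieland–Miescher ketone, (8aS)-8a-methyl-3,4,8,8a-tetrahydronaphthalene-1,6(2H,7H)-dione | O=C1CCCC2=CC(=O)CC[C@]12C | intermediate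
6 | (4aS,5S)-5-hydroxy-4a-methyl-4,4a,5,6,7,8-hexahydronaphthalen-2(3H)-one (9β-OH) | O[C@H]1CCCC2=CC(=O)CC[C@]12C | intermediate
7 | (4aS,5S)-5-(benzyloxy)-4a-methyl-4,4a,5,6,7,8-hexahydronaphthalen-2(3H)-one | c1ccccc1CO[C@H]1CCCC2=CC(=O)CC[C@]12C | intermediate
8 | (4aS,5S)-5-(benzyloxy)-1,4a-dimethyl-4,4a,5,6,7,8-hexahydronaphthalen-2(3H)-one | c1ccccc1CO[C@H]1CCCC2=C(C)C(=O)CC[C@]12C | intermediate (not isolated)
9 | (4aS,5S)-5-(benzyloxy)-1,1,4a-trimethyl-3,4,4a,5,6,7-hexahydronaphthalen-2(1H)-one | c1ccccc1CO[C@H]1CCC=C2C(C)(C)C(=O)CC[C@]12C | intermediate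
10 | hydrazone of 9 | c1ccccc1CO[C@H]1CCC=C2C(C)(C)C(=NN)CC[C@]12C | intermediate (not isolated)
11 | (1S,8aS)-1-(benzyloxy)-5,5,8a-trimethyl-1,2,3,5,6,7,8,8a-octahydronaphthalene | c1ccccc1CO[C@H]1CCC=C2C(C)(C)CCC[C@]12C | intermediate
12 | 6α-boryl adduct (5α-H, 6α-BH2, 9β-OBn) | B[C@H]1CC[C@H](OCc3ccccc3)[C@@]2(C)CCCC(C)(C)[C@H]12 | intermediate (not isolated)
13 | (1S,4S,4aS,8aS)-4-(benzyloxy)-4a,8,8-trimethyldecahydronaphthalen-1-ol (6α-OH, 9β-OBn) | O[C@H]1CC[C@H](OCc3ccccc3)[C@@]2(C)CCCC(C)(C)[C@H]12 | intermediate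
14 | tert-butyldimethylsilyl ether of 13 (6α-OTBS, 9β-OBn) | CC(C)(C)[Si](C)(C)O[C@H]1CC[C@H](OCc3ccccc3)[C@@]2(C)CCCC(C)(C)[C@H]12 | intermediate
15 | (1S,4S,4aS,8aS)-4-[(tert-butyldimethylsilyl)oxy]-5,5,8a-trimethyldecahydronaphthalen-1-ol (9β-OH) | CC(C)(C)[Si](C)(C)O[C@H]1CC[C@H](O)[C@@]2(C)CCCC(C)(C)[C@H]12 | intermediate
16 | (4S,4aS,8aS)-4-[(tert-butyldimethylsilyl)oxy]-5,5,8a-trimethyloctahydronaphthalen-1(2H)-one | CC(C)(C)[Si](C)(C)O[C@H]1CCC(=O)[C@@]2(C)CCCC(C)(C)[C@H]12 | intermediate
17 | lithium Δ8-enolate of 16 | CC(C)(C)[Si](C)(C)O[C@H]1CC=C(O[Li])[C@@]2(C)CCCC(C)(C)[C@H]12 | intermediate (not isolated)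
18 | (2R,4S,4aS,8aS)-4-[(tert-butyldimethylsilyl)oxy]-2,5,5,8a-tetramethyloctahydronaphthalen-1(2H)-one (8α-Me) | CC(C)(C)[Si](C)(C)O[C@H]1C[C@@H](C)C(=O)[C@@]2(C)CCCC(C)(C)[C@H]12 | intermediate
19 | tert-butyldimethyl{[(1S,3R,4aS,8aS)-3,4a,8,8-tetramethyl-4-methylidenedecahydronaphthalen-1-yl]oxy}silane | CC(C)(C)[Si](C)(C)O[C@H]1C[C@@H](C)C(=C)[C@@]2(C)CCCC(C)(C)[C@H]12 | intermediate
20 | 9α,11-spiro-epoxide of 19 (oxirane O on the α face, CH2 β; C9 = R) | CC(C)(C)[Si](C)(C)O[C@H]1C[C@@H](C)[C@]3(CO3)[C@@]2(C)CCCC(C)(C)[C@H]12 | intermediate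
21 | (1R,2R,4S,4aS,8aS)-4-[(tert-butyldimethylsilyl)oxy]-2,5,5,8a-tetramethyl-1-[4-(trimethylsilyl)but-3-yn-1-yl]decahydronaphthalen-1-ol | CC(C)(C)[Si](C)(C)O[C@H]1C[C@@H](C)[C@](O)(CCC#C[Si](C)(C)C)[C@@]2(C)CCCC(C)(C)[C@H]12 | intermediate
22 | (1R,2R,4S,4aS,8aS)-1-(but-3-yn-1-yl)-4-[(tert-butyldimethylsilyl)oxy]-2,5,5,8a-tetramethyldecahydronaphthalen-1-ol | CC(C)(C)[Si](C)(C)O[C@H]1C[C@@H](C)[C@](O)(CCC#C)[C@@]2(C)CCCC(C)(C)[C@H]12 | intermediate
23 | dilithio derivative of 22 (lithium 9-alkoxide, lithium acetylide) | CC(C)(C)[Si](C)(C)O[C@H]1C[C@@H](C)[C@](O[Li])(CCC#C[Li])[C@@]2(C)CCCC(C)(C)[C@H]12 | intermediate (not isolated)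
24 | (1R,2R,4S,4aS,8aS)-4-[(tert-butyldimethylsilyl)oxy]-1-(5-hydroxypent-3-yn-1-yl)-2,5,5,8a-tetramethyldecahydronaphthalen-1-ol | CC(C)(C)[Si](C)(C)O[C@H]1C[C@@H](C)[C@](O)(CCC#CCO)[C@@]2(C)CCCC(C)(C)[C@H]12 | intermediate
25 | sodium cyclic vinylalanate from 24 (Al on C13, cis to the C15–O; drawn with the 9-OH not metalated) | CC(C)(C)[Si](C)(C)O[C@H]1C[C@@H](C)[C@](O)(CCC3=CCO[Al-]3(OCCOC)OCCOC)[C@@]2(C)CCCC(C)(C)[C@H]12.[Na+] | intermediate (not isolated)
26 | (1R,2R,4S,4aS,8aS)-4-[(tert-butyldimethylsilyl)oxy]-1-[(3Z)-5-hydroxy-3-iodopent-3-en-1-yl]-2,5,5,8a-tetramethyldecahydronaphthalen-1-ol | CC(C)(C)[Si](C)(C)O[C@H]1C[C@@H](C)[C@](O)(CC/C(I)=C/CO)[C@@]2(C)CCCC(C)(C)[C@H]12 | intermediate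
27 | 3-{2-[(1R,2R,4S,4aS,8aS)-4-[(tert-butyldimethylsilyl)oxy]-1-hydroxy-2,5,5,8a-tetramethyldecahydronaphthalen-1-yl]ethyl}furan-2(5H)-one | CC(C)(C)[Si](C)(C)O[C@H]1C[C@@H](C)[C@](O)(CCC3=CCOC3=O)[C@@]2(C)CCCC(C)(C)[C@H]12 | intermediate
28 | 3-{2-[(1R,2R,4S,4aS,8aS)-1,4-dihydroxy-2,5,5,8a-tetramethyldecahydronaphthalen-1-yl]ethyl}furan-2(5H)-one | O[C@H]1C[C@@H](C)[C@](O)(CCC3=CCOC3=O)[C@@]2(C)CCCC(C)(C)[C@H]12 | intermediate
29 | (1S,3R,4R,4aS,8aS)-4-hydroxy-3,4a,8,8-tetramethyl-4-[2-(2-oxo-2,5-dihydrofuran-3-yl)ethyl]decahydronaphthalen-1-yl acetate (6α-acetoxy-9α-hydroxylabd-13-en-16,15-olide) | CC(=O)O[C@H]1C[C@@H](C)[C@](O)(CCC2=CCOC2=O)[C@@]2(C)CCCC(C)(C)[C@H]12 | target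

**Totals**
Total step count: 20. Longest linear sequence: 20 steps (the route is fully linear from 1 and 2).

**Steps most likely to fail, with fallbacks**

Step 12, the Wittig methylenation of the hindered, enolisable ketone, may stall. The fallback is a Peterson olefination that sets out from 18: Me3SiCH2Li with CeCl3 (THF, −78 °C) adds to the carbonyl to give the β-hydroxysilane F1 (either C9 epimer serves), and KH in THF then brings about syn-elimination to come back to the route at 19.

Step 13, the epoxidation, may go to the wrong face of the alkene. If the peracid prefers the β face, the same steric bias should steer a carbon nucleophile to that face as well. The fallback therefore sets out from ketone 18 and adds the organocerium reagent made from BrMgCH2CH2C≡CSiMe3 and CeCl3 (THF, −78 °C) directly to the C9 carbonyl. This gives carbinol 21, where it comes back to the route; steps 12 to 14 are skipped and no new compound F0 is made.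

Step 14, the SN2 opening at the neopentyl-type C11, may be too slow with the propargylic lithium reagent. The fallback sets out from epoxide 20: the more reactive allylMgCl with catalytic CuI (copper monoiodide; THF, −30 °C) gives the homoallylic carbinol F2. Ozonolysis (O3, CH2Cl2/MeOH, −78 °C; Me2S) gives the aldehyde, which closes onto the 9-OH as the spiro-lactol F3. Dimethyl (1-diazo-2-oxopropyl)phosphonate (Ohira–Bestmann reagent) with K2CO3 in MeOH then homologates it to the terminal alkyne, coming back to the route at 22.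

**Further compounds**
F1 | step 12 | 9-hydroxy-9-[(trimethylsilyl)methyl] adduct of 18 (β-hydroxysilane; 9β-OH epimer drawn) | CC(C)(C)[Si](C)(C)O[C@H]1C[C@@H](C)[C@@](O)(C[Si](C)(C)C)[C@@]2(C)CCCC(C)(C)[C@H]12
F0 | step 13 | none | none
F2 | step 14 | (1R,2R,4S,4aS,8aS)-1-(but-3-en-1-yl)-4-[(tert-butyldimethylsilyl)oxy]-2,5,5,8a-tetramethyldecahydronaphthalen-1-ol | CC(C)(C)[Si](C)(C)O[C@H]1C[C@@H](C)[C@](O)(CCC=C)[C@@]2(C)CCCC(C)(C)[C@H]12
F3 | step 14 | spiro-lactol (9,13-epoxy-13-ol, anomer mixture) from ozonolysis of F2 | CC(C)(C)[Si](C)(C)O[C@H]1C[C@@H](C)[C@]3(CCC(O)O3)[C@@]2(C)CCCC(C)(C)[C@H]12
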